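Cuts: the three MOM ethers; then C4–C4a of ring C; then O1–C2 (vinylic C–O), C2–C3 (formyl carbon), C1'–CH2 (oxirane opening) and the C6'–CH2 bond of the prenyl group (Claisen rearrangement).
Enabling feature: C4 of ring C is an aryl ketone carbon bonded to C4a, the ring A carbon ortho to the O1-bearing C8a. The chain O1–C2=C3(C1')–C4 can therefore hang on the ring A oxygen with the crowded C3–C1' bond already made, and a carbanion at C4a can reach C4.
Forward: rings A and B are bought as benzenes. Ring B is fully substituted first, lengthened to the arylacetic N-methoxy-N-methylamide, formylated and joined to ring A through O1–C2. Ring C is the only ring formed and it closes last.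
Stereochemistry: the target has no stereocentre. Only the Z geometry of C2=C3 in the cyclisation precursor matters (amide cis to aryloxy); it is set by O-sulfonylation of a lithium chelate and kept in a retentive vinylic substitution.

Key step: step 15

Remark: Ar denotes the ring B unit 3-methoxy-4,6-bis(methoxymethoxy)-2-(3-methylbut-2-en-1-yl)phenyl (isoflavone positions 5', 4', 2', 6') and MOM = CH2OCH3; rotation about C3–C1' is assumed fast enough that no axial descriptor is needed, and the 3-hydroxyacrylamide of step 11 is drawn as its hydrogen-bonded Z enol although it equilibrates with the aldehyde form.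

Step 1
Reactants: 1 2,4-dihydroxybenzaldehyde
Product: 2 5-bromo-2,4-dihydroxybenzaldehyde
Conditions: Br2 (1.0 equiv), AcOH, 15–20 °C
Reagents that add atoms: bromine, BrBr
Why: Electrophilic aromatic bromination should go to C5, which is para to the 2-hydroxyl, ortho to the 4-hydroxyl and less crowded than C3, and this bromine marks the later C1' of ring B.

Step 2
Reactants: 2 5-bromo-2,4-dihydroxybenzaldehyde
Product: 3 5-bromo-2,4-bis(methoxymethoxy)benzaldehyde
Conditions: MOMCl (3 equiv), iPr2NEt (4 equiv), CH2Cl2, 0 °C to reflux
Reagents that add atoms: chloromethyl methyl ether (MOMCl), COCCl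
Why: Williamson-type O-alkylation of both phenols, the hydrogen-bonded 2-hydroxyl needing the excess reagent and gentle heating, gives acetal ethers that withstand the later base and organolithium steps and can be removed together at the end.

Step 3
Reactants: 3 5-bromo-2,4-bis(methoxymethoxy)benzaldehyde
Product: 5 5-bromo-2,4-bis(methoxymethoxy)phenol, via aryl formate 4 (not isolated)
Conditions: mCPBA, CH2Cl2, 0 °C to rt; aq NaHCO3 wash; K2CO3 (0.2 equiv), MeOH, rt
Reagents that add atoms: 3-chloroperoxybenzoic acid (mCPBA), O=C(OO)c1cccc(Cl)c1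
Why: Baeyer–Villiger oxidation of an electron-rich benzaldehyde (the Dakin-type conversion) proceeds with migration of the dialkoxyaryl group to formate 4, which methanolysis cleaves to the phenol whose oxygen becomes the 5'-methoxy oxygen.

Step 4
Reactants: 5 5-bromo-2,4-bis(methoxymethoxy)phenol; 6 3-chloro-3-methylbut-1-yne
Product: 7 1-bromo-2,4-bis(methoxymethoxy)-5-[(2-methylbut-3-yn-2-yl)oxy]benzene
Conditions: DBU (1.3 equiv), CuCl2·2H2O (1 mol %), MeCN, 0 °C
Reagents that add atoms: none
Why: Copper-catalysed O-alkylation of phenols with tertiary propargylic halides is the standard entry to 1,1-dimethylpropargyl aryl ethers and avoids a direct displacement at a tertiary carbon.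

Step 5
Reactants: 7 1-bromo-2,4-bis(methoxymethoxy)-5-[(2-methylbut-3-yn-2-yl)oxy]benzene
Product: 8 1-bromo-2,4-bis(methoxymethoxy)-5-[(2-methylbut-3-en-2-yl)oxy]benzene
Conditions: H2 (1 atm), 5% Pd/CaCO3 poisoned with Pb(OAc)2, quinoline, EtOAc, rt
Reagents that add atoms: none
Why: Poisoned-palladium semihydrogenation (Lindlar reduction) stops at the terminal alkene and leaves the aryl bromide and the acetals untouched, giving the 1,1-dimethylallyl ether needed for the sigmatropic shift.

Step 6
Reactants: 8 1-bromo-2,4-bis(methoxymethoxy)-5-[(2-methylbut-3-en-2-yl)oxy]benzene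
Product: 9 3-bromo-4,6-bis(methoxymethoxy)-2-(3-methylbut-2-en-1-yl)phenol
Conditions: N,N-diethylaniline, 130 °C
Reagents that add atoms: none
Why: The aromatic Claisen rearrangement, a [3,3]-sigmatropic shift with allyl inversion, can end productively only at the one free ortho carbon because the other ortho carbon and the para carbon carry MOM-oxy groups, so the tertiary ether becomes the prenyl group at C6' between the oxygen and the bromine.

Step 7
Reactants: 9 3-bromo-4,6-bis(methoxymethoxy)-2-(3-methylbut-2-en-1-yl)phenol
Product: 10 2-bromo-4-methoxy-1,5-bis(methoxymethoxy)-3-(3-methylbut-2-en-1-yl)benzene (Ar–Br)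
Conditions: MeI (1.5 equiv), K2CO3, DMF, rt
Reagents that add atoms: iodomethane, CI
Why: Williamson O-methylation of the only free phenol fixes the 5'-methoxy group and completes the pentasubstituted ring B.

Step 8
Reactants: 10 Ar–Br; 11 oxirane (ethylene oxide)
Product: 13 2-Ar-ethan-1-ol, via aryllithium 12 (not isolated)
Conditions: n-BuLi (1.05 equiv), THF, −78 °C; oxirane (3 equiv, THF solution), −78 °C to rt; H2O
Reagents that add atoms: none
Why: Bromine–lithium exchange gives an aryllithium stabilised by the neighbouring MOM oxygen, and SN2 opening of the small, unhindered epoxide by 2,6-disubstituted aryllithiums is a standard two-carbon homologation.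

Step 9
Reactants: 13 2-Ar-ethan-1-ol
Product: 14 2-Ar-acetic acid
Conditions: TEMPO (0.2 equiv), PhI(OAc)2 (2.2 equiv), aq MeCN, rt
Reagents that add atoms: water, O
Why: Oxoammonium-mediated oxidation of the primary alcohol through the aldehyde hydrate to the acid is selective for the carbinol and spares the trisubstituted alkene, the acetals and the electron-rich arene.

Step 10
Reactants: 14 2-Ar-acetic acid
Product: 16 2-Ar-N-methoxy-N-methylacetamide, via acylimidazole 15 (not isolated)
Conditions: CDI (1.2 equiv), CH2Cl2, rt; MeNH(OMe)·HCl (1.5 equiv), rt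
Reagents that add atoms: N,O-dimethylhydroxylamine hydrochloride, CNOC.Cl
Why: Activation as the acylimidazole followed by aminolysis is a standard amide synthesis in which the liberated imidazole takes up the hydrogen chloride, so the MOM groups meet no free acid.

Step 11
Reactants: 16 2-Ar-N-methoxy-N-methylacetamide
Product: 18 (2Z)-2-Ar-3-hydroxy-N-methoxy-N-methylprop-2-enamide, via lithium enolate 17 (not isolated)
Conditions: LiN(iPr)2 (2.5 equiv), THF, −78 °C; HCO2Et (6 equiv), −78 to 0 °C; AcOH
Reagents that add atoms: ethyl formate, CCOC=O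
Why: Crossed Claisen condensation (α-formylation) of the benzylic amide enolate with a non-enolisable and sterically small formate is driven by deprotonation of the product and brings in C2 of ring C.

Step 12
Reactants: 18 (2Z)-2-Ar-3-hydroxy-N-methoxy-N-methylprop-2-enamide
Product: 20 (2Z)-2-Ar-N-methoxy-N-methyl-3-(tosyloxy)prop-2-enamide, via lithium chelate 19 (not isolated)
Conditions: LiN(SiMe3)2 (1.05 equiv), THF, −78 °C; Ts2O (1.1 equiv), −78 to 0 °C
Reagents that add atoms: p-toluenesulfonic anhydride (Ts2O), Cc1ccc(cc1)S(=O)(=O)OS(=O)(=O)c1ccc(C)cc1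
Why: In THF lithium binds the enolate oxygen and the amide oxygen in a six-membered chelate, so stereoselective enol tosylation of this α-formyl carbonyl compound should trap the geometry in which the oxygen is cis to the amide.

Step 13
Reactants: 21 4-bromoresorcinol
Product: 22 2-bromo-5-(methoxymethoxy)phenol
Conditions: K2CO3 (2.5 equiv), MOMCl (1.0 equiv, slow addition), acetone, 0 °C
Reagents that add atoms: chloromethyl methyl ether (MOMCl), COCCl
Why: Williamson-type O-alkylation with both phenoxides available should favour the oxygen para to bromine, which is unhindered and the more basic, over the oxygen flanked by bromine, while slow addition of one equivalent limits the bis-ether and chromatography removes the minor isomers.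

Step 14
Reactants: 20 (2Z)-2-Ar-N-methoxy-N-methyl-3-(tosyloxy)prop-2-enamide; 22 2-bromo-5-(methoxymethoxy)phenol
Product: 23 (2Z)-2-Ar-3-[2-bromo-5-(methoxymethoxy)phenoxy]-N-methoxy-N-methylprop-2-enamide
Conditions: 22 (1.0 equiv), K2CO3 (1.1 equiv), DMF, 0 °C to rt, protected from light
Reagents that add atoms: none
Why: Nucleophilic vinylic substitution by addition–elimination at the β-carbon of the β-sulfonyloxyacrylamide forms O1–C2, and because tosylate leaves the transient α-carbanion after the shorter rotation the Z geometry should be retained, provided that no excess phenoxide is present to re-add and equilibrate the product.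

Step 15
Reactants: 23 (2Z)-2-Ar-3-[2-bromo-5-(methoxymethoxy)phenoxy]-N-methoxy-N-methylprop-2-enamide
Product: 26 7,2',4'-tris-O-(methoxymethyl)kwakhurin [3-Ar-7-(methoxymethoxy)-4H-chromen-4-one], via aryllithium 24 (not isolated), via lithium carbinolamine alkoxide 25 (not isolated)
Conditions: t-BuLi (2.05 equiv), THF (0.02 M), −95 °C, then to −40 °C; AcOH (3 equiv) in THF, −40 °C to rt
Reagents that add atoms: none
Why: Proposed new method: at −95 °C tert-butyllithium should exchange the C4a bromine, which is activated by the ortho oxygen, much faster than it adds to the hindered, donor-stabilised acrylamide or removes a proton, and its second equivalent destroys the tert-butyl bromide, so aryllithium 24 is the only carbanion present. In the Z isomer the amide carbon lies next to C4a and ring B has already twisted the amide out of the alkene plane, so its π* orbital faces the C–Li bond and 24 should close by 6-exo-trig attack on the carbonyl carbon, forming C4–C4a and ring C. Alkoxide 25 is held by lithium chelation to the N-methoxy oxygen and should release MeNHOMe only on the acetic acid quench, when no organolithium is left to add to the chromone. The closest known reaction type is the Parham cyclisation of 2-haloaryl ethers and 2-haloarylalkyl chains onto tethered N-methoxy-N-methylamides or carboxylates, which gives chroman-4-ones and benzo-fused cyclic ketones; new here is the unsaturated tether that carries a potential leaving group at C2. Regiochemistry is not left to the electronics of ring A: only the carbon that carried bromine is metalated, so C8, the other position ortho to O1, stays untouched, and no acid that could attack the prenyl alkene or the acetals is needed. No stereocentre is created in 26, since the carbinolamine carbon of 25 becomes the planar C4 carbonyl.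

Step 16
Reactants: 26 7,2',4'-tris-O-(methoxymethyl)kwakhurin
Product: 27 kwakhurin (7,2',4'-trihydroxy-5'-methoxy-6'-prenylisoflavone)
Conditions: p-TsOH·H2O (0.3 equiv), MeOH, 45 °C
Reagents that add atoms: none
Why: Acid-catalysed transacetalisation to methanol removes all three phenolic MOM groups, and since neither the 2'- nor the 4'-hydroxyl is ortho to the prenyl group at C6', acid-induced chroman formation has no pathway under these mild conditions.

Compound list
1 | 2,4-dihydroxybenzaldehyde | O=Cc1ccc(O)cc1O | starting material
2 | 5-bromo-2,4-dihydroxybenzaldehyde | O=Cc1cc(Br)c(O)cc1O | intermediate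
3 | 5-bromo-2,4-bis(methoxymethoxy)benzaldehyde | O=Cc1cc(Br)c(OCOC)cc1OCOC | intermediate
4 | 5-bromo-2,4-bis(methoxymethoxy)phenyl formate | O=COc1cc(Br)c(OCOC)cc1OCOC | intermediate
5 | 5-bromo-2,4-bis(methoxymethoxy)phenol | Oc1cc(Br)c(OCOC)cc1OCOC | intermediate
6 | 3-chloro-3-methylbut-1-yne | C#CC(C)(C)Cl | starting material
7 | 1-bromo-2,4-bis(methoxymethoxy)-5-[(2-methylbut-3-yn-2-yl)oxy]benzene | C#CC(C)(C)Oc1cc(Br)c(OCOC)cc1OCOC | intermediate
8 | 1-bromo-2,4-bis(methoxymethoxy)-5-[(2-methylbut-3-en-2-yl)oxy]benzene | C=CC(C)(C)Oc1cc(Br)c(OCOC)cc1OCOC | intermediate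
9 | 3-bromo-4,6-bis(methoxymethoxy)-2-(3-methylbut-2-en-1-yl)phenol | Oc1c(OCOC)cc(OCOC)c(Br)c1CC=C(C)C | intermediate
10 | 2-bromo-4-methoxy-1,5-bis(methoxymethoxy)-3-(3-methylbut-2-en-1-yl)benzene (Ar–Br) | COc1c(OCOC)cc(OCOC)c(Br)c1CC=C(C)C | intermediate
11 | oxirane (ethylene oxide) | C1CO1 | starting material
12 | aryllithium Ar–Li | [Li]c1c(OCOC)cc(OCOC)c(OC)c1CC=C(C)C | intermediate
13 | 2-Ar-ethan-1-ol | COc1c(OCOC)cc(OCOC)c(CCO)c1CC=C(C)C | intermediate
14 | 2-Ar-acetic acid | COc1c(OCOC)cc(OCOC)c(CC(=O)O)c1CC=C(C)C | intermediate
15 | 2-Ar-1-(imidazol-1-yl)ethan-1-one (acylimidazole) | COc1c(OCOC)cc(OCOC)c(CC(=O)n2ccnc2)c1CC=C(C)C | intermediate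
16 | 2-Ar-N-methoxy-N-methylacetamide | COc1c(OCOC)cc(OCOC)c(CC(=O)N(C)OC)c1CC=C(C)C | intermediate
17 | lithium enolate of 16 | [Li]OC(=Cc1c(OCOC)cc(OCOC)c(OC)c1CC=C(C)C)N(C)OC | intermediate
18 | (2Z)-2-Ar-3-hydroxy-N-methoxy-N-methylprop-2-enamide | CON(C)C(=O)/C(=C\O)c1c(OCOC)cc(OCOC)c(OC)c1CC=C(C)C | intermediate
19 | lithium chelate (Z lithium enolate of 18) | CON(C)C(=O)/C(=C\O[Li])c1c(OCOC)cc(OCOC)c(OC)c1CC=C(C)C | intermediate
20 | (2Z)-2-Ar-N-methoxy-N-methyl-3-(tosyloxy)prop-2-enamide | CON(C)C(=O)/C(=C\OS(=O)(=O)c1ccc(C)cc1)c1c(OCOC)cc(OCOC)c(OC)c1CC=C(C)C | intermediate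
21 | 4-bromoresorcinol | Oc1ccc(Br)c(O)c1 | starting material
22 | 2-bromo-5-(methoxymethoxy)phenol | COCOc1ccc(Br)c(O)c1 | intermediate
23 | (2Z)-2-Ar-3-[2-bromo-5-(methoxymethoxy)phenoxy]-N-methoxy-N-methylprop-2-enamide | CON(C)C(=O)/C(=C\Oc1cc(OCOC)ccc1Br)c1c(OCOC)cc(OCOC)c(OC)c1CC=C(C)C | intermediate
24 | aryllithium from 23 (Li at C4a) | CON(C)C(=O)/C(=C\Oc1cc(OCOC)ccc1[Li])c1c(OCOC)cc(OCOC)c(OC)c1CC=C(C)C | intermediate
25 | lithium 3-Ar-4-[methoxy(methyl)amino]-7-(methoxymethoxy)-4H-chromen-4-olate (racemic) | CON(C)C1(O[Li])c2ccc(OCOC)cc2OC=C1c3c(OCOC)cc(OCOC)c(OC)c3CC=C(C)C | intermediate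
26 | 7,2',4'-tris-O-(methoxymethyl)kwakhurin | COc1c(OCOC)cc(OCOC)c(-c2coc3cc(OCOC)ccc3c2=O)c1CC=C(C)C | intermediate
27 | kwakhurin | COc1c(O)cc(O)c(-c2coc3cc(O)ccc3c2=O)c1CC=C(C)C | target

Total step count: 16. Longest linear sequence: 15 steps (steps 1–12 and 14–16, from 1).

Steps most likely to fail

1. Step 15.
- What may go wrong:
  - tert-Butyllithium may add at C2 with expulsion of the aryloxide, or attack the amide, before the exchange is complete.
  - 24 may capture a proton before it closes, either from C2–H or from the position between two MOM-oxy groups of another molecule.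
  - 24 may fragment by loss of the enolate oxygen towards an aryne.
  - 25 may collapse early.
- Fallback (known chemistry, the deoxybenzoin order of events): it sets out from 22 and 16 and rejoins the route at 26. Two equivalents of n-BuLi (deprotonation, then bromine–lithium exchange) would convert 22 into lithium 2-lithio-5-(methoxymethoxy)phenolate F1. Its addition to amide 16 gives the dilithium tetrahedral adduct F2, which on aqueous work-up releases the 2-hydroxydeoxybenzoin 2-Ar-1-[2-hydroxy-4-(methoxymethoxy)phenyl]ethan-1-one F3. Heating F3 with N,N-dimethylformamide dimethyl acetal gives the enaminoketone F4, whose phenol oxygen displaces dimethylamine at the new carbon and closes ring C to 26. Here C4–C4a is made intermolecularly and O1–C2 closes the ring.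

2. Step 14.
- What may go wrong:
  - The sulfonyl group may transfer from 20 to the phenoxide by attack at sulfur.
  - The Z geometry may erode through rotation in the carbanion or through re-addition of phenoxide.
  - In 3-alkoxy-2-arylacrylic derivatives the isomer with oxygen trans to the carbonyl is usually the more stable, so any equilibration works against 23, and only the Z isomer can close in step 15.
- Fallback (the same C4–C4a closure one oxidation level lower, where no alkene geometry exists): it sets out from 16 (with 22) and rejoins at 26. Enolate 17 is trapped with monomeric formaldehyde to give racemic 2-Ar-3-hydroxy-N-methoxy-N-methylpropanamide F5. Mitsunobu etherification with 22 (PPh3, DIAD) gives racemic 2-Ar-3-[2-bromo-5-(methoxymethoxy)phenoxy]-N-methoxy-N-methylpropanamide F6. t-BuLi converts F6 into the aryllithium F7, which closes onto the amide, as in the classical Parham route to chroman-4-ones, through the lithium alkoxide F8 to the racemic isoflavanone 3-Ar-7-(methoxymethoxy)chroman-4-one F9. Dehydrogenation of F9 with DDQ in dioxane restores C2=C3 and gives 26.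

3. Step 11.
- What may go wrong:
  - C-formylation of the enolate may be incomplete because the 2,6-disubstituted aryl group shields both faces.
  - Retro-Claisen deformylation may occur on work-up.
  - Base may induce loss of formaldehyde from the N-methoxy group.
- Fallback (thermal aminomethylenation instead of an enolate condensation): it sets out from 16 and rejoins at 18. Heating 16 with tert-butoxybis(dimethylamino)methane gives 2-Ar-3-(dimethylamino)-N-methoxy-N-methylprop-2-enamide F10. Brief two-phase hydrolysis with cold dilute aqueous oxalic acid in THF exchanges the dimethylamino group for hydroxyl and gives 18 without loss of the MOM groups.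

Further compounds
F1 | step 15 | lithium 2-lithio-5-(methoxymethoxy)phenolate | [Li]Oc1cc(OCOC)ccc1[Li]
F2 | step 15 | dilithium tetrahedral adduct of F1 and 16 (racemic) | CON(C)C(O[Li])(Cc1c(OCOC)cc(OCOC)c(OC)c1CC=C(C)C)c1ccc(OCOC)cc1O[Li]
F3 | step 15 | 2-Ar-1-[2-hydroxy-4-(methoxymethoxy)phenyl]ethan-1-one | COc1c(OCOC)cc(OCOC)c(CC(=O)c2ccc(OCOC)cc2O)c1CC=C(C)C
F4 | step 15 | 2-Ar-3-(dimethylamino)-1-[2-hydroxy-4-(methoxymethoxy)phenyl]prop-2-en-1-one | COc1c(OCOC)cc(OCOC)c(C(=CN(C)C)C(=O)c2ccc(OCOC)cc2O)c1CC=C(C)C
F5 | step 14 | 2-Ar-3-hydroxy-N-methoxy-N-methylpropanamide (racemic) | COc1c(OCOC)cc(OCOC)c(C(CO)C(=O)N(C)OC)c1CC=C(C)C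
F6 | step 14 | 2-Ar-3-[2-bromo-5-(methoxymethoxy)phenoxy]-N-methoxy-N-methylpropanamide (racemic) | COc1c(OCOC)cc(OCOC)c(C(COc2cc(OCOC)ccc2Br)C(=O)N(C)OC)c1CC=C(C)C
F7 | step 14 | aryllithium from F6 (racemic) | COc1c(OCOC)cc(OCOC)c(C(COc2cc(OCOC)ccc2[Li])C(=O)N(C)OC)c1CC=C(C)C
F8 | step 14 | lithium 3-Ar-4-[methoxy(methyl)amino]-7-(methoxymethoxy)chroman-4-olate (racemic) | CON(C)C1(O[Li])c2ccc(OCOC)cc2OCC1c3c(OCOC)cc(OCOC)c(OC)c3CC=C(C)C
F9 | step 14 | 3-Ar-7-(methoxymethoxy)chroman-4-one (racemic isoflavanone) | COc1c(OCOC)cc(OCOC)c(C2COc3cc(OCOC)ccc3C2=O)c1CC=C(C)C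
F10 | step 11 | 2-Ar-3-(dimethylamino)-N-methoxy-N-methylprop-2-enamide | COc1c(OCOC)cc(OCOC)c(C(=CN(C)C)C(=O)N(C)OC)c1CC=C(C)C
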